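The easiest step with these flasks was a subtraction, so I began there, counting the substrate left and not the product made.

| flask | substrate | reagent | temperature | remark | time |
|---|---|---|---|---|---|
| spring | 0.023 M | 0.088 M | 95 °C | run made earlier |  |
| dawn | 0.16 M | 0.088 M | 110 °C | run made earlier |  |
| south | 0.12 M | 0.0880 M | 110 °C |  | 40 h |
| west | 0.040 M | 0.0880 M | 110 °C |  | 40 h |
| north-west | 0.25 M | 0.0880 M | 110 °C |  | 40 h |
| south-east | 0.088 M | 0.0880 M | 110 °C |  | 40 h |

- spring (time / h: product / %, substrate / %): 8.00: 1.3, 98.2; 20.0: 0, 100.7; 40.0: 2.3, 100.1; 60.0: 0, 99.8
- dawn (time / h: product / %, substrate / %): 8.00: 1.9, 96.6; 15.0: 28.6, 73.1; 20.0: 47.2, 54.4; 30.0: 54.7, 46.6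

(each reading ± 1 percentage point)

- the analysis behind the earlier runs scatters by 1 percentage point, standard deviation
- steps that have been proposed: substrate + reagent -> product; substrate + reagent + product -> 2 product

* all flasks from highest to lowest amount of product, in percent of the substrate charged, at 40 h (south / west / north-west / south-east)
* the same order at 6.0 d (south / west / north-west / south-east)
* the amount of product, in percent of the substrate charged of the flask you put first, at 40 h
* the amount of product, in percent of the substrate charged of the flask you put last, at 40 h

Each proposed step spends one substrate and one reagent, so [substrate] and [reagent] fall together. I therefore named the reagent allowance 0.0880 M: the concentration of substrate that the reagent charge can remove. Where it is smaller than [substrate] at the start, reagent is the limiting reagent, and the fraction left stops at one minus the allowance over that charge.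

I took two ways to the same number in the dawn run. The charges gave a floor of 45.0 %. The last reading, at 30.0 h, showed 46.6 % of substrate, so 0.0854 M had gone. The gap of 1.6 percentage points stood against a scatter of 1 point, and these numbers come from different things, so I trusted the allowance.

In the spring run the two ways parted. The allowance exceeded the 0.023 M of substrate charged, so the subtraction gave no floor, yet the reading at 60.0 h was still 99.8 %. That flask was also cooler, but the readings stood, so the subtraction was the one that cheated: it says where a flask stops, not when it arrives.

My reckoning therefore gave floors of 64.8 % for north-west and 26.7 % for south. West has a charge below the allowance, and south-east has one equal to it, so neither has a floor and both needed the dawn curve.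

The forecast gave south-east > south > north-west > west at 40 h, with south-east at 77 % and west at 18 %, and west > south-east > south > north-west at 6.0 d. Of the last flask it said: “West is still in induction”.

The flasks gave south-east > south > north-west > west, with south-east at 76.7 % and west at 13.6 %, and west > south-east > south > north-west at 6.0 d.

    substrate + reagent → product (k = 2.18 × 10⁻⁷ /M/s, Ea = 110 kJ/mol)
    substrate + reagent + product → 2 product (k = 0.0116 /M²/s, Ea = 57.0 kJ/mol)
    (constants at 110 °C)

North-west held 65 % of its substrate at 40.0 h, with reagent at 0 %, which is the floor I had reckoned from the allowance with no rate constant. West held 86 % at 40.0 h because its time was short: its product stood at 13.6 % then, and at 100 % by 400 h. The shrinking reagent was not the reason.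

A neighbour like south-east, charged with 0.22 M of substrate, has a floor of 60.0 % from the same allowance. It held 60.0 % of substrate at 40.0 h.

(The readings were generated by integration from invented constants; noise was put on by code.)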